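## The problem

Compound 21 is an 8–5′ neolignan diester. Its core is a 2,3-dihydrobenzofuran whose benzo ring (ring A) carries a methoxy group at C7 and a three-carbon chain at C5; C2 carries a guaiacyl ring (ring B) and C3 carries an oxymethyl carbon (C9). The C9 oxygen is acylated by (E)-p-coumaric acid and the chain terminus by (Z)-ferulic acid, so two primary alcohols must be told apart and given different cinnamoyl groups. There are only two stereocentres, C2 (R) and C3 (S), and they are trans. C2 is a benzylic ether carbon para to the oxygen of ring B and ionises easily in acid, so under equilibrating conditions its configuration follows C3. C3 cannot be corrected from C2 in the same way, so the absolute configuration has to be invested in C3. The (Z)-ferulate isomerises with light, phenoxide, nucleophilic catalysts and radicals; both cinnamate double bonds exclude hydrogenolysis; the esters exclude late hydride or hydroxide; three phenols must be freed last without any of this happening. The feature that allows a short route is that C3 is a benzylic CH of ring A between the oxygenated methylene C9 and the carbinol-level carbon C2: C3 and C9 are the α and β carbons of a ring A styrene, and C2 is the carbonyl carbon of a ring B aldehyde.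

## Retrosynthesis

**21 from 20.** The last cut is of three aryl O–Si bonds, leading back to the tris(triisopropylsilyl) ether 20. Silyl ethers are preferred to benzyl ethers, whose hydrogenolysis would saturate both cinnamates, and to acyl groups, whose removal would not spare the two esters. 20 is no simpler in skeleton, but it keeps every phenol masked through the end game. The forward step must free three phenols without opening an ester or turning the Z alkene.

**20 from 19 and 6.** The Z double bond of the feruloyl unit is cut between Cα and Cβ, giving phosphonoacetate 19 and silylated vanillin 6. The neighbouring cut, the acyl C–O bond with a preformed (Z)-ferulic acid, would need a separate synthesis of that acid, and its activation as an acylpyridinium invites Z to E isomerisation. Forming the alkene on the substrate under kinetic Z control reuses aldehyde 6, already made for the key step. The forward reaction must give Z selectivity at low temperature with an electron-rich aldehyde and must leave the E ester alone.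

**19 from 18, and 18 from 16.** The chain acyl C–O bond is cut to alcohol 18, and 18 is traced to the allyl compound 16 by removing the terminal hydroxyl. Keeping the chain alcohol latent as an allyl group until C9–OH is acylated means the two primary alcohols never coexist, so no protecting group is spent on telling them apart. The price is a hydroboration that must choose a terminal alkene over a cinnamate.

**16 from 12 and 15.** The C9 acyl C–O bond is cut to alcohol 12 and (E)-4-silyloxycinnamic acid 15, which comes from p-coumaric acid 13 in one operation. An E cinnamic acid tolerates carbodiimide activation, so this is a routine esterification of the only free hydroxyl.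

**12 from 10, and 10 from 9.** The O1–C2 bond is cut, opening the heterocycle to the 2-aryl-1-arylpropane-1,3-diol 10 with the ring A oxygen masked as a methoxymethyl ether. This cut is preferred to cutting C2–C3 or C3–C3a with ring closure, because the closure then runs through the ring B stabilised cation at C2. The carbinol configuration of 10 becomes irrelevant and only C3 has to be set. The acetal is chosen so that its removal and the ring closure share one acid treatment. 10 comes from boronate 9 by turning C9–B into C9–O with retention.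

**9 from 4, 7 and 6.** Two bonds are cut at once, C2–C3 and C9–B, which dissolves 9 into styrene 4, bis(pinacolato)diboron 7 and aldehyde 6. Against an aldol disconnection of the same C2–C3 bond, this needs no arylacetic acid and no auxiliary, and it delivers C9 at the right oxidation level. The forward reaction must place boron on C9 and copper on C3, set C3 by ligand control, and let the styrene win over the aldehyde and the allyl group for the copper boryl.

**4 from 1, and 6 from 5.** Styrene 4 is traced through aldehyde 3 and salicylaldehyde 2 to eugenol 1 by methylenation, O-protection and ortho-formylation. Ring A, its methoxy group and the latent C5 chain are thus bought intact. Aldehyde 6 is silylated vanillin 5.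

## Roads not taken

**Alternative 1:** The C2–C3 bond is cut with the ring still to be closed. Aryldiazoacetate A2, in which the ring A oxygen carries the ring B benzyl group, is decomposed by Rh2(S-PTTL)4 (dirhodium tetrakis[N-phthaloyl-(S)-tert-leucinate], divalent rhodium). The carbene carbon (C3) inserts into one of the two benzylic C–H bonds next to oxygen and gives the cis ester A1 with C2 as in the target.
- Merits: the heterocycle is closed and both centres are set in one catalytic step, by a reaction type established for this ring system. The key step adopted here cannot claim that.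
- Weak points for 21: the insertion gives cis, so C3 must be epimerised next to the ester and the ester then reduced to reach the C9 alcohol. The diazo ester needs an arylacetate, an O-benzylation and a diazo transfer. The benzyl ethers that suit the carbene step cannot be removed by hydrogenolysis once a cinnamate is present, and the phenol and chain benzyl ethers are not distinguished, so protecting groups would have to be exchanged before the esters go on.
- Comparison: in precedent and in direct control of C2 this road is the better one. The adopted plan sets against it a shorter path (three steps from eugenol to the key substrate, C9 at the alcohol level straight after oxidation, no epimerisation or reduction) and a chain terminus and phenol protection that fit the end game unchanged.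

**Alternative 2:** Ring A is made last by cutting C3a–C4 and C7a–C7. Silyl ketene acetal A4, a 2-silyloxy-4,5-dihydrofuran that already holds C2 and C3 trans, would act as dienophile towards 3,5-dibromo-2-pyrone A5. Cycloaddition, loss of CO2 and loss of silanol on heating would give dibromide A3.
- Merits: the two stereocentres sit on a simple five-membered ring, where established asymmetric methods can make them, and no new catalytic reaction is needed.
- Weak points: ring A of 21 is available intact from eugenol with allyl and methoxy in place, so building it is a detour. The two bromides of A3 must then be differentiated into a C7 methoxy group and a C5 three-carbon chain, which means one C–O and one C–C coupling with site selectivity, then chain elaboration. The hot aromatisation exposes the acid-labile C2, and the pivalate and methoxymethyl groups would need exchange.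
- Comparison: its stereochemistry rests on safer ground than an untested copper step, but it is several steps longer after the key step. The adopted plan carries only the risk of step 5, and a fallback in known chemistry covers that.

**Alternative 3:** The C3–C3a and C9–O bonds are cut. Aryl iodide A7 is the ether of an ortho-iodinated eugenol with an enantioenriched 1-arylallyl alcohol. With Bu3SnH it gives an aryl radical at C3a that adds 5-exo to the inner vinyl carbon (C3), and TEMPO captures the C9 radical to give A6. N–O cleavage with zinc would give alcohol 12 itself.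
- Merits: the reaction type is established, the conditions are neutral, the allyl and silyl groups are those of the adopted route, and the two routes meet at 12.
- Weak points: the absolute configuration is stored at C2, the centre that ionises. The cyclisation is kinetic and only moderately trans-selective. Any cis isomer, if equilibrated through the C2 cation, becomes the enantiomer of the trans compound, so imperfect diastereoselectivity turns into loss of enantiopurity unless isomers are separated. The branched aryl allyl ether needs its own asymmetric step with a hindered phenol, and tin residues must be removed.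
- Comparison: in precedent this is the stronger key step, and in step count it is about equal. The adopted plan sets against it that chirality is stored at the non-labile C3 while the labile C2 is left to equilibrate, so imperfect diastereoselectivity costs nothing.

Key step: step 5

Remark 1: [bis(2,2,2-trifluoroethoxy)phosphoryl]acetic acid is treated as a purchasable reagent.
Remark 2: the sense of induction of the bisphosphine in step 5 is not known in advance for this ortho-alkoxy styrene; the enantiomer of the ligand that gives the 2R boronate is the one to be used.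

## Route

**Step 1**
Reactants: 1 eugenol (4-allyl-2-methoxyphenol)
Product: 2 5-allyl-2-hydroxy-3-methoxybenzaldehyde
Conditions: MgCl2, Et3N, (CH2O)n, MeCN, reflux; aq. HCl work-up
Reagents that add atoms: paraformaldehyde (as formaldehyde), C=O
Why: Magnesium phenoxide-directed ortho-formylation (Casnati–Skattebøl): formaldehyde is delivered inside the magnesium chelate to the only free position ortho to the phenol, and a second formaldehyde oxidises the benzylic alkoxide by hydride transfer; the allyl group is inert.

**Step 2**
Reactants: 2 5-allyl-2-hydroxy-3-methoxybenzaldehyde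
Product: 3 5-allyl-3-methoxy-2-(methoxymethoxy)benzaldehyde
Conditions: MOMCl, iPr2NEt, CH2Cl2, 0 °C to rt
Reagents that add atoms: chloromethyl methyl ether, COCCl
Why: O-alkylation of the phenol by the reactive α-chloro ether under amine base; the acetal withstands the ylide, copper alkoxide and perborate that follow and leaves under the acid that later closes the ring.

**Step 3**
Reactants: 3 5-allyl-3-methoxy-2-(methoxymethoxy)benzaldehyde
Product: 4 5-allyl-1-methoxy-2-(methoxymethoxy)-3-vinylbenzene
Conditions: Ph3PCH3Br, KOtBu, THF, 0 °C to rt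
Reagents that add atoms: methyltriphenylphosphonium bromide, C[P+](c1ccccc1)(c1ccccc1)c1ccccc1.[Br-]
Why: Wittig methylenation of a non-enolisable aryl aldehyde; the allyl group and the acetal are untouched.

**Step 4**
Reactants: 5 vanillin
Product: 6 3-methoxy-4-(triisopropylsilyloxy)benzaldehyde
Conditions: TIPSCl, imidazole, DMF, rt
Reagents that add atoms: chlorotriisopropylsilane, CC(C)[Si](Cl)(C(C)C)C(C)C
Why: Imidazole-mediated silylation of a phenol; the bulky silyl ether is chosen because it must survive alkoxide, perborate and methanolic HCl before a final fluoride cleavage.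

**Step 5**
Reactants: 4 5-allyl-1-methoxy-2-(methoxymethoxy)-3-vinylbenzene; 7 bis(pinacolato)diboron; 6 3-methoxy-4-(triisopropylsilyloxy)benzaldehyde
Product: 9 (2R)-2-[5-allyl-3-methoxy-2-(methoxymethoxy)phenyl]-1-[3-methoxy-4-(triisopropylsilyloxy)phenyl]-3-(4,4,5,5-tetramethyl-1,3,2-dioxaborolan-2-yl)propan-1-ol (both C1 epimers), via O-pinacolboryl ether 8 (not isolated)
Conditions: CuCl (5 mol %), Ph-BPE [1,2-bis(2,5-diphenylphospholan-1-yl)ethane, single enantiomer] (6 mol %), NaOtBu (10 mol %), 7 (1.1 equiv), THF, 0 °C to rt, 6 added over several hours by syringe pump; aq. NH4Cl work-up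
Reagents that add atoms: none
Why: Proposed new method: NaOtBu turns CuCl and the bisphosphine into LCu–OtBu, which with 7 gives the monovalent copper boryl LCu–Bpin; this adds syn across the vinyl group of 4 with boron on the terminal carbon (C9) and copper on the benzylic carbon (C3), the regiochemistry general for vinylarenes. The benzylic copper adds to the carbonyl carbon of 6 to form C2–C3, and the copper alkoxide exchanges with 7 to give boryl ether 8 and LCu–Bpin again; aqueous work-up hydrolyses 8 to 9. The closest known reactions are the copper-boryl three-component couplings of vinylarenes with imines (enantioselective) and with CO2, those of allenes and 1,3-dienes with aldehydes, and the CuH-mediated coupling of vinylarenes with ketones, all of which pass through the same kind of organocopper; new here is the intermolecular capture of a boryl-derived benzylic copper by an aldehyde. No ring is closed. C3 is set by the chiral bisphosphine, which chooses the face of the styrene at insertion, and the C–C bond formation is expected to transfer that configuration as it does with imines. The carbinol centre is left uncontrolled on purpose because step 7 erases it. The selectivity needed is insertion of the vinylarene ahead of 1,2-borylation of the aldehyde and ahead of the allyl group: the aldehyde is electron-rich and kept at low concentration by slow addition, the styrene is present in full from the start, and an unactivated monosubstituted alkene inserts into a bisphosphine copper boryl far more slowly than a vinylarene.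

**Step 6**
Reactants: 9 (2R)-boronate carbinol
Product: 10 (2S)-2-[5-allyl-3-methoxy-2-(methoxymethoxy)phenyl]-1-[3-methoxy-4-(triisopropylsilyloxy)phenyl]propane-1,3-diol (both C1 epimers)
Conditions: NaBO3·4H2O, THF/H2O, rt
Reagents that add atoms: sodium perborate tetrahydrate, [Na+].[O-]OB=O.O.O.O.O
Why: Oxidation of the C–B bond by 1,2-migration of C9 from boron to oxygen in the peroxoborate, with retention and without touching C3 (the descriptor changes from R to S only because oxygen replaces boron); perborate is mild enough for the aryl silyl ether, the acetal and both alkenes.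

**Step 7**
Reactants: 10 (2S)-1,3-diol
Product: 12 [(2R,3S)-5-allyl-7-methoxy-2-[3-methoxy-4-(triisopropylsilyloxy)phenyl]-2,3-dihydrobenzofuran-3-yl]methanol (trans), via free phenol triol 11 (not isolated)
Conditions: HCl (ca. 1 M in MeOH), rt to 40 °C
Reagents that add atoms: none
Why: Acid removes the methoxymethyl group and ionises the benzylic carbinol to a cation stabilised by the para-silyloxy ring B, which the ring A oxygen captures to close O1–C2 (five-membered ring by intramolecular capture of a benzylic cation, the known acid cyclisation of 2-(2-hydroxyaryl)-1-arylpropane-1,3-diols). C2 is set by C3: the aryl group takes the face anti to the C9 hydroxymethyl group, and reversible ionisation at C2 lets both carbinol epimers converge on the trans isomer. Methanol traps the methoxymethyl cation as dimethoxymethane and so keeps formaldehyde off the 1,3-diol.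

**Step 8**
Reactants: 13 (E)-p-coumaric acid
Product: 15 (E)-3-[4-(triisopropylsilyloxy)phenyl]prop-2-enoic acid, via bis-silylated coumaric acid 14 (not isolated)
Conditions: TIPSCl (2.2 equiv), imidazole, DMF, rt; then K2CO3, MeOH/THF/H2O, 0 °C; aq. HCl to pH 3
Reagents that add atoms: chlorotriisopropylsilane, CC(C)[Si](Cl)(C(C)C)C(C)C
Why: Silylation of both acidic hydroxyls followed by selective solvolysis of the silyl ester, which is far more labile to carbonate than the aryl silyl ether; the E alkene is not involved.

**Step 9**
Reactants: 12 trans (2R,3S) alcohol; 15 (E)-3-[4-(triisopropylsilyloxy)phenyl]prop-2-enoic acid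
Product: 16 [(2R,3S)-5-allyl-7-methoxy-2-[3-methoxy-4-(triisopropylsilyloxy)phenyl]-2,3-dihydrobenzofuran-3-yl]methyl (E)-3-[4-(triisopropylsilyloxy)phenyl]prop-2-enoate
Conditions: EDC·HCl, DMAP, CH2Cl2, 0 °C to rt
Reagents that add atoms: none
Why: Steglich esterification of the only free hydroxyl; an E cinnamic acid keeps its geometry through the acylpyridinium, and no stereocentre takes part.

**Step 10**
Reactants: 16 allyl coumarate
Product: 18 [(2R,3S)-5-(3-hydroxypropyl)-7-methoxy-2-[3-methoxy-4-(triisopropylsilyloxy)phenyl]-2,3-dihydrobenzofuran-3-yl]methyl (E)-3-[4-(triisopropylsilyloxy)phenyl]prop-2-enoate, via B-alkyl-9-BBN adduct 17 (not isolated)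
Conditions: 9-BBN, THF, 0 °C to rt; then NaBO3·4H2O, H2O, rt
Reagents that add atoms: 9-borabicyclo[3.3.1]nonane, B1C2CCCC1CCC2 (its atoms are in 17 only); sodium perborate tetrahydrate, [Na+].[O-]OB=O.O.O.O.O (supplies the hydroxyl oxygen)
Why: Anti-Markovnikov hydroboration–oxidation; the hindered dialkylborane adds to a terminal alkene much faster than to a conjugated, electron-poor 1,2-disubstituted cinnamate, and perborate oxidises the alkylborane without saponifying the ester.

**Step 11**
Reactants: 18 primary alcohol
Product: 19 3-[(2R,3S)-7-methoxy-2-[3-methoxy-4-(triisopropylsilyloxy)phenyl]-3-({[(E)-3-(4-triisopropylsilyloxyphenyl)prop-2-enoyl]oxy}methyl)-2,3-dihydrobenzofuran-5-yl]propyl [bis(2,2,2-trifluoroethoxy)phosphoryl]acetate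
Conditions: (CF3CH2O)2P(O)CH2CO2H, EDC·HCl, DMAP (cat.), CH2Cl2, 0 °C to rt
Reagents that add atoms: [bis(2,2,2-trifluoroethoxy)phosphoryl]acetic acid, OC(=O)CP(=O)(OCC(F)(F)F)OCC(F)(F)F
Why: Carbodiimide esterification of an unhindered primary alcohol with an acidic phosphonoacetic acid, a routine way to install a Z-selective olefination handle.

**Step 12**
Reactants: 19 phosphonoacetate; 6 3-methoxy-4-(triisopropylsilyloxy)benzaldehyde
Product: 20 3-[(2R,3S)-7-methoxy-2-[3-methoxy-4-(triisopropylsilyloxy)phenyl]-3-({[(E)-3-(4-triisopropylsilyloxyphenyl)prop-2-enoyl]oxy}methyl)-2,3-dihydrobenzofuran-5-yl]propyl (Z)-3-[3-methoxy-4-(triisopropylsilyloxy)phenyl]prop-2-enoate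
Conditions: KN(SiMe3)2, 18-crown-6, THF, −78 °C, then 6; light excluded from here on
Reagents that add atoms: none
Why: Still–Gennari variant of the Horner–Wadsworth–Emmons reaction: with the electron-poor trifluoroethyl phosphonate and a dissociated potassium counter-ion, elimination from the kinetically formed adduct outruns its equilibration, which gives Z cinnamates from aryl aldehydes; at −78 °C the stabilised anion leaves the other ester alone.

**Step 13**
Reactants: 20 tris(triisopropylsilyl) ether
Product: 21 3-[(2R,3S)-2-(4-hydroxy-3-methoxyphenyl)-3-({[(E)-3-(4-hydroxyphenyl)prop-2-enoyl]oxy}methyl)-7-methoxy-2,3-dihydrobenzofuran-5-yl]propyl (Z)-3-(4-hydroxy-3-methoxyphenyl)prop-2-enoate (CNP0267960.2)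
Conditions: Bu4NF, AcOH (1:1, 3.5 equiv each), THF, 0 °C, dark
Reagents that add atoms: none
Why: Fluoride cleavage of aryl silyl ethers; acetic acid protonates each phenoxide as it forms, which suppresses ester cleavage and phenoxide-assisted Z to E isomerisation, and neither stereocentre is exposed to acid or base strong enough to ionise C2.

## Compound list

1 | eugenol (4-allyl-2-methoxyphenol) | C=CCc1ccc(O)c(OC)c1 | starting material
2 | 5-allyl-2-hydroxy-3-methoxybenzaldehyde | C=CCc1cc(OC)c(O)c(C=O)c1 | intermediate
3 | 5-allyl-3-methoxy-2-(methoxymethoxy)benzaldehyde | C=CCc1cc(OC)c(OCOC)c(C=O)c1 | intermediate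
4 | 5-allyl-1-methoxy-2-(methoxymethoxy)-3-vinylbenzene | C=CCc1cc(OC)c(OCOC)c(C=C)c1 | intermediate
5 | vanillin | COc1cc(C=O)ccc1O | starting material
6 | 3-methoxy-4-(triisopropylsilyloxy)benzaldehyde | COc1cc(C=O)ccc1O[Si](C(C)C)(C(C)C)C(C)C | intermediate
7 | bis(pinacolato)diboron | CC1(C)OB(OC1(C)C)B1OC(C)(C)C(C)(C)O1 | starting material
8 | O-pinacolboryl ether of 9, (2R), both C1 epimers (not isolated) | C=CCc1cc(OC)c(OCOC)c(c1)[C@@H](CB1OC(C)(C)C(C)(C)O1)C(OB1OC(C)(C)C(C)(C)O1)c1ccc(O[Si](C(C)C)(C(C)C)C(C)C)c(OC)c1 | intermediate
9 | (2R)-2-[5-allyl-3-methoxy-2-(methoxymethoxy)phenyl]-1-[3-methoxy-4-(triisopropylsilyloxy)phenyl]-3-(4,4,5,5-tetramethyl-1,3,2-dioxaborolan-2-yl)propan-1-ol, both C1 epimers | C=CCc1cc(OC)c(OCOC)c(c1)[C@@H](CB1OC(C)(C)C(C)(C)O1)C(O)c1ccc(O[Si](C(C)C)(C(C)C)C(C)C)c(OC)c1 | intermediate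
10 | (2S)-2-[5-allyl-3-methoxy-2-(methoxymethoxy)phenyl]-1-[3-methoxy-4-(triisopropylsilyloxy)phenyl]propane-1,3-diol, both C1 epimers | C=CCc1cc(OC)c(OCOC)c(c1)[C@@H](CO)C(O)c1ccc(O[Si](C(C)C)(C(C)C)C(C)C)c(OC)c1 | intermediate
11 | (2S)-2-(5-allyl-2-hydroxy-3-methoxyphenyl)-1-[3-methoxy-4-(triisopropylsilyloxy)phenyl]propane-1,3-diol, both C1 epimers (not isolated) | C=CCc1cc(OC)c(O)c(c1)[C@@H](CO)C(O)c1ccc(O[Si](C(C)C)(C(C)C)C(C)C)c(OC)c1 | intermediate
12 | [(2R,3S)-5-allyl-7-methoxy-2-[3-methoxy-4-(triisopropylsilyloxy)phenyl]-2,3-dihydrobenzofuran-3-yl]methanol (trans) | C=CCc1cc(OC)c2c(c1)[C@@H](CO)[C@H](c1ccc(O[Si](C(C)C)(C(C)C)C(C)C)c(OC)c1)O2 | intermediate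
13 | (E)-p-coumaric acid | OC(=O)/C=C/c1ccc(O)cc1 | starting material
14 | triisopropylsilyl (E)-3-[4-(triisopropylsilyloxy)phenyl]prop-2-enoate (not isolated) | CC(C)[Si](C(C)C)(C(C)C)OC(=O)/C=C/c1ccc(O[Si](C(C)C)(C(C)C)C(C)C)cc1 | intermediate
15 | (E)-3-[4-(triisopropylsilyloxy)phenyl]prop-2-enoic acid | OC(=O)/C=C/c1ccc(O[Si](C(C)C)(C(C)C)C(C)C)cc1 | intermediate
16 | [(2R,3S)-5-allyl-7-methoxy-2-[3-methoxy-4-(triisopropylsilyloxy)phenyl]-2,3-dihydrobenzofuran-3-yl]methyl (E)-3-[4-(triisopropylsilyloxy)phenyl]prop-2-enoate | C=CCc1cc(OC)c2c(c1)[C@@H](COC(=O)/C=C/c1ccc(O[Si](C(C)C)(C(C)C)C(C)C)cc1)[C@H](c1ccc(O[Si](C(C)C)(C(C)C)C(C)C)c(OC)c1)O2 | intermediate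
17 | 9-{3-[(2R,3S)-benzofuranyl]propyl}-9-borabicyclo[3.3.1]nonane, the hydroboration adduct of 16 (not isolated) | C(CCB1C2CCCC1CCC2)c1cc(OC)c2c(c1)[C@@H](COC(=O)/C=C/c1ccc(O[Si](C(C)C)(C(C)C)C(C)C)cc1)[C@H](c1ccc(O[Si](C(C)C)(C(C)C)C(C)C)c(OC)c1)O2 | intermediate
18 | [(2R,3S)-5-(3-hydroxypropyl)-7-methoxy-2-[3-methoxy-4-(triisopropylsilyloxy)phenyl]-2,3-dihydrobenzofuran-3-yl]methyl (E)-3-[4-(triisopropylsilyloxy)phenyl]prop-2-enoate | OCCCc1cc(OC)c2c(c1)[C@@H](COC(=O)/C=C/c1ccc(O[Si](C(C)C)(C(C)C)C(C)C)cc1)[C@H](c1ccc(O[Si](C(C)C)(C(C)C)C(C)C)c(OC)c1)O2 | intermediate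
19 | [bis(2,2,2-trifluoroethoxy)phosphoryl]acetate of 18, (2R,3S) | FC(F)(F)COP(=O)(OCC(F)(F)F)CC(=O)OCCCc1cc(OC)c2c(c1)[C@@H](COC(=O)/C=C/c1ccc(O[Si](C(C)C)(C(C)C)C(C)C)cc1)[C@H](c1ccc(O[Si](C(C)C)(C(C)C)C(C)C)c(OC)c1)O2 | intermediate
20 | tris(triisopropylsilyl) ether of 21, (2R,3S), E coumarate, Z ferulate | COc1cc(/C=C\C(=O)OCCCc2cc(OC)c3c(c2)[C@@H](COC(=O)/C=C/c2ccc(O[Si](C(C)C)(C(C)C)C(C)C)cc2)[C@H](c2ccc(O[Si](C(C)C)(C(C)C)C(C)C)c(OC)c2)O3)ccc1O[Si](C(C)C)(C(C)C)C(C)C | intermediate
21 | 3-[(2R,3S)-2-(4-hydroxy-3-methoxyphenyl)-3-({[(E)-3-(4-hydroxyphenyl)prop-2-enoyl]oxy}methyl)-7-methoxy-2,3-dihydrobenzofuran-5-yl]propyl (Z)-3-(4-hydroxy-3-methoxyphenyl)prop-2-enoate | COc1cc(/C=C\C(=O)OCCCc2cc(OC)c3c(c2)[C@@H](COC(=O)/C=C/c2ccc(O)cc2)[C@H](c2ccc(O)c(OC)c2)O3)ccc1O | target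

## Step count and least certain steps

Total: 13 steps. Longest linear sequence: 11 steps (1, 2, 3, 5, 6, 7, 9, 10, 11, 12, 13).

**Step 5 (key step, proposed new method).**
- Most likely failure: 1,2-addition of the copper boryl to the aldehyde, or protonation or β-hydride loss of the benzylic copper, outrunning the three-component pathway. The aldehyde is the more electrophilic partner for a copper boryl, and the benzylic copper must wait for it under slow addition. Incomplete enantiocontrol at C3 is the second risk.
- Fallback in known chemistry, setting out from aldehyde 3 and returning at diol 10: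
  - van Leusen reductive cyanation of 3 (TosMIC, KOtBu, then MeOH) gives [5-allyl-3-methoxy-2-(methoxymethoxy)phenyl]acetonitrile F1.
  - Hydrolysis (KOH, aqueous EtOH, reflux) gives [5-allyl-3-methoxy-2-(methoxymethoxy)phenyl]acetic acid F2.
  - Mixed-anhydride coupling (PivCl, Et3N, then lithiated (R)-4-benzyloxazolidin-2-one) gives the N-arylacetyl oxazolidinone F3.
  - Enolisation with Bu2BOTf and iPr2NEt and addition to 6 gives the Evans syn aldol F4.
  - LiBH4 removes the auxiliary and gives 10 as its single (1R,2S) epimer, with C2 set by the auxiliary.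

**Step 7.**
- Most likely failure: erosion of the trans preference or of C3 through reversible ionisation and E1 loss of the C3 proton, and capture of acetal-derived formaldehyde by the free 1,3-diol, because the diol and the benzylic cation coexist in acid.
- Fallback, setting out from boronate 9 and returning at 12: the ring is closed before boron is oxidised. Methanolic HCl applied to 9, which has no free primary hydroxyl, gives (2R,3R)-5-allyl-7-methoxy-2-[3-methoxy-4-(triisopropylsilyloxy)phenyl]-3-[(4,4,5,5-tetramethyl-1,3,2-dioxaborolan-2-yl)methyl]-2,3-dihydrobenzofuran F5. NaBO3·4H2O then gives 12.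

**Step 10.**
- Most likely failure: reduction or hydroboration of the conjugated coumarate double bond and partial ester cleavage in the oxidative work-up, because a borane and a basic peroxide meet an enoate.
- Fallback, setting out from 12 and returning at 19: the chain is oxidised before any ester is present.
  - Silylation of C9–OH (TBSCl, imidazole) gives the tert-butyldimethylsilyl ether F6.
  - 9-BBN then NaBO3·4H2O gives the chain alcohol F7.
  - Carbodiimide coupling with [bis(2,2,2-trifluoroethoxy)phosphoryl]acetic acid gives the phosphonoacetate F8.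
  - HF·pyridine removes the alkyl silyl ether faster than the aryl ones and gives the C9 alcohol F9.
  - Esterification of F9 with 15 (EDC·HCl, DMAP) gives 19.

**Step 12.**
- Most likely failure: incomplete Z selectivity, or sluggish addition that forces warming and lets the adducts equilibrate, because the aldehyde is electron-rich.
- Fallback, setting out from 18 (with aldehyde 6) and returning at 20: the Z alkene is made by syn addition of hydrogen to an alkyne.
  - Corey–Fuchs reaction of 6 (CBr4, PPh3) gives [4-(2,2-dibromoethenyl)-2-methoxyphenoxy]triisopropylsilane F10.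
  - n-BuLi then CO2 gives 3-[3-methoxy-4-(triisopropylsilyloxy)phenyl]prop-2-ynoic acid F11.
  - Esterification of 18 with F11 (DCC, cat. DMAP, −20 °C) gives the arylpropynoate ester F12.
  - Semi-hydrogenation (H2, Pd/CaCO3 poisoned with Pb(OAc)2, quinoline, EtOAc) gives 20.

**Step 13.**
- Most likely failure: Z to E isomerisation of the ferulate during desilylation, through its phenoxide (which lowers the rotation barrier of the push–pull alkene) or by stray light.
- Fallback, setting out from 18 and returning at 21: the Z alkene is created after the phenols are free. The arylpropynoate ester F12 is prepared from 18 as described for step 12. Desilylation of F12 with Bu4NF/AcOH gives the triphenol arylpropynoate F13. Semi-hydrogenation of F13 over Pd/CaCO3 poisoned with Pb(OAc)2 gives 21 directly.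

## Further compounds

F1 | step 5 | [5-allyl-3-methoxy-2-(methoxymethoxy)phenyl]acetonitrile | C=CCc1cc(OC)c(OCOC)c(CC#N)c1
F2 | step 5 | [5-allyl-3-methoxy-2-(methoxymethoxy)phenyl]acetic acid | C=CCc1cc(OC)c(OCOC)c(CC(=O)O)c1
F3 | step 5 | (4R)-4-benzyl-3-{[5-allyl-3-methoxy-2-(methoxymethoxy)phenyl]acetyl}-1,3-oxazolidin-2-one | C=CCc1cc(OC)c(OCOC)c(CC(=O)N2[C@H](Cc3ccccc3)COC2=O)c1
F4 | step 5 | (4R)-4-benzyl-3-{(2R,3R)-2-[5-allyl-3-methoxy-2-(methoxymethoxy)phenyl]-3-hydroxy-3-[3-methoxy-4-(triisopropylsilyloxy)phenyl]propanoyl}-1,3-oxazolidin-2-one | C=CCc1cc(OC)c(OCOC)c(c1)[C@@H](C(=O)N1[C@H](Cc2ccccc2)COC1=O)[C@@H](O)c1ccc(O[Si](C(C)C)(C(C)C)C(C)C)c(OC)c1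
F5 | step 7 | (2R,3R)-5-allyl-7-methoxy-2-[3-methoxy-4-(triisopropylsilyloxy)phenyl]-3-[(4,4,5,5-tetramethyl-1,3,2-dioxaborolan-2-yl)methyl]-2,3-dihydrobenzofuran (trans) | C=CCc1cc(OC)c2c(c1)[C@@H](CB1OC(C)(C)C(C)(C)O1)[C@H](c1ccc(O[Si](C(C)C)(C(C)C)C(C)C)c(OC)c1)O2
F6 | step 10 | tert-butyl{[(2R,3S)-5-allyl-7-methoxy-2-[3-methoxy-4-(triisopropylsilyloxy)phenyl]-2,3-dihydrobenzofuran-3-yl]methoxy}dimethylsilane | C=CCc1cc(OC)c2c(c1)[C@@H](CO[Si](C)(C)C(C)(C)C)[C@H](c1ccc(O[Si](C(C)C)(C(C)C)C(C)C)c(OC)c1)O2
F7 | step 10 | 3-[(2R,3S)-3-[(tert-butyldimethylsilyloxy)methyl]-7-methoxy-2-[3-methoxy-4-(triisopropylsilyloxy)phenyl]-2,3-dihydrobenzofuran-5-yl]propan-1-ol | OCCCc1cc(OC)c2c(c1)[C@@H](CO[Si](C)(C)C(C)(C)C)[C@H](c1ccc(O[Si](C(C)C)(C(C)C)C(C)C)c(OC)c1)O2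
F8 | step 10 | 3-[(2R,3S)-3-[(tert-butyldimethylsilyloxy)methyl]-7-methoxy-2-[3-methoxy-4-(triisopropylsilyloxy)phenyl]-2,3-dihydrobenzofuran-5-yl]propyl [bis(2,2,2-trifluoroethoxy)phosphoryl]acetate | FC(F)(F)COP(=O)(OCC(F)(F)F)CC(=O)OCCCc1cc(OC)c2c(c1)[C@@H](CO[Si](C)(C)C(C)(C)C)[C@H](c1ccc(O[Si](C(C)C)(C(C)C)C(C)C)c(OC)c1)O2
F9 | step 10 | 3-[(2R,3S)-3-(hydroxymethyl)-7-methoxy-2-[3-methoxy-4-(triisopropylsilyloxy)phenyl]-2,3-dihydrobenzofuran-5-yl]propyl [bis(2,2,2-trifluoroethoxy)phosphoryl]acetate | FC(F)(F)COP(=O)(OCC(F)(F)F)CC(=O)OCCCc1cc(OC)c2c(c1)[C@@H](CO)[C@H](c1ccc(O[Si](C(C)C)(C(C)C)C(C)C)c(OC)c1)O2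
F10 | step 12 | [4-(2,2-dibromoethenyl)-2-methoxyphenoxy]triisopropylsilane | BrC(Br)=Cc1ccc(O[Si](C(C)C)(C(C)C)C(C)C)c(OC)c1
F11 | step 12 | 3-[3-methoxy-4-(triisopropylsilyloxy)phenyl]prop-2-ynoic acid | OC(=O)C#Cc1ccc(O[Si](C(C)C)(C(C)C)C(C)C)c(OC)c1
F12 | step 12 | 3-[(2R,3S)-7-methoxy-2-[3-methoxy-4-(triisopropylsilyloxy)phenyl]-3-({[(E)-3-(4-triisopropylsilyloxyphenyl)prop-2-enoyl]oxy}methyl)-2,3-dihydrobenzofuran-5-yl]propyl 3-[3-methoxy-4-(triisopropylsilyloxy)phenyl]prop-2-ynoate | COc1cc(C#CC(=O)OCCCc2cc(OC)c3c(c2)[C@@H](COC(=O)/C=C/c2ccc(O[Si](C(C)C)(C(C)C)C(C)C)cc2)[C@H](c2ccc(O[Si](C(C)C)(C(C)C)C(C)C)c(OC)c2)O3)ccc1O[Si](C(C)C)(C(C)C)C(C)C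
F13 | step 13 | 3-[(2R,3S)-2-(4-hydroxy-3-methoxyphenyl)-3-({[(E)-3-(4-hydroxyphenyl)prop-2-enoyl]oxy}methyl)-7-methoxy-2,3-dihydrobenzofuran-5-yl]propyl 3-(4-hydroxy-3-methoxyphenyl)prop-2-ynoate | COc1cc(C#CC(=O)OCCCc2cc(OC)c3c(c2)[C@@H](COC(=O)/C=C/c2ccc(O)cc2)[C@H](c2ccc(O)c(OC)c2)O3)ccc1O
A1 | alternative 1 | methyl (2R,3S)-2-(4-benzyloxy-3-methoxyphenyl)-5-(3-benzyloxypropyl)-7-methoxy-2,3-dihydrobenzofuran-3-carboxylate (cis) | c1ccccc1COCCCc1cc(OC)c2c(c1)[C@H](C(=O)OC)[C@H](c1ccc(OCc3ccccc3)c(OC)c1)O2
A2 | alternative 1 | methyl 2-diazo-2-[2-(4-benzyloxy-3-methoxybenzyloxy)-5-(3-benzyloxypropyl)-3-methoxyphenyl]acetate | COC(=O)C(=[N+]=[N-])c1cc(CCCOCc2ccccc2)cc(OC)c1OCc1ccc(OCc2ccccc2)c(OC)c1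
A3 | alternative 2 | (2R,3S)-5,7-dibromo-2-[3-methoxy-4-(methoxymethoxy)phenyl]-3-(pivaloyloxymethyl)-2,3-dihydrobenzofuran (trans) | Brc1cc(Br)c2c(c1)[C@@H](COC(=O)C(C)(C)C)[C@H](c1ccc(OCOC)c(OC)c1)O2
A4 | alternative 2 | trans-2-(tert-butyldimethylsilyloxy)-5-[3-methoxy-4-(methoxymethoxy)phenyl]-4-(pivaloyloxymethyl)-4,5-dihydrofuran | CC(C)(C)[Si](C)(C)OC1=C[C@@H](COC(=O)C(C)(C)C)[C@H](c2ccc(OCOC)c(OC)c2)O1
A5 | alternative 2 | 3,5-dibromo-2H-pyran-2-one | O=c1occ(Br)cc1Br
A6 | alternative 3 | (2R,3S)-5-allyl-7-methoxy-2-[3-methoxy-4-(triisopropylsilyloxy)phenyl]-3-[(2,2,6,6-tetramethylpiperidin-1-yloxy)methyl]-2,3-dihydrobenzofuran (trans) | C=CCc1cc(OC)c2c(c1)[C@@H](CON1C(C)(C)CCCC1(C)C)[C@H](c1ccc(O[Si](C(C)C)(C(C)C)C(C)C)c(OC)c1)O2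
A7 | alternative 3 | (R)-1-[3-methoxy-4-(triisopropylsilyloxy)phenyl]prop-2-en-1-yl 4-allyl-2-iodo-6-methoxyphenyl ether | C=CCc1cc(OC)c(O[C@H](C=C)c2ccc(O[Si](C(C)C)(C(C)C)C(C)C)c(OC)c2)c(I)c1
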